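The red run reads 18% of target at 4.00 h and 21% at 15.0 h, though at the first of those times a third of its partner was still to be fed. So late partner adds little there.

| flask | substrate | partner | remark | time |
|---|---|---|---|---|
| violet | 20 mM | 7.3 mM (fed, over 6.0 h) | run made earlier; the fed solution adds 0.50 times the starting volume |  |
| red | 20 mM | 11 mM (fed, over 6.0 h) | run made earlier; the fed solution adds 0.50 times the starting volume |  |
| dusk | 20 mM | 16.0 mM (fed, over 6.0 h) | the fed solution adds 0.50 times the starting volume | 15 h |
| midnight | 20 mM | 10.0 mM | everything together at the start, the whole solution of partner included, so that from the start the volume is larger by 0.50 times the starting volume | 15 h |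

| violet: time / h | violet: target / % | red: time / h | red: target / % |
|---|---|---|---|
| 1.33 | 5 | 1.33 | 6 |
| 2.50 | 6 | 4.00 | 18 |
| 4.00 | 11 | 8.00 | 19 |
| 8.00 | 17 | 10.0 | 22 |
| 15.0 | 17 | 15.0 | 21 |

(standard deviation of a reading: 2 percentage points)

- percentages count the substrate that a species holds: one homo product counts as two
- target is meant together with its crystals
- every charge counts on the volume at the start, and the solution that is fed holds the whole dose
- solid, in amounts per volume of the solution: crystals
- reactions considered so far: partner + intermediate -> target; 2 intermediate -> homo product; substrate -> intermediate; crystals <-> target

1. which one finishes higher in amount of target, in percent of the substrate charged ("neither" within 2 percentage points) (dusk / midnight / neither)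
2. amount of target at the end, in percent of the substrate charged, dusk
3. amount of target at the end, in percent of the substrate charged, midnight

Each target holds one partner, so the last reading of the red run puts 38.2% of its partner charge in target, and that of the violet run 46.6%, both with the scatter of the readings. This share of the charged partner that ends in target is the capture (the conversion of partner), and target in percent of substrate is capture times partner charged over substrate charged.

At red's capture, dusk gives 30.5%. But the capture read in the violet run, on the smaller dose, is higher than that read in the red run, so this reckoning puts dusk below that figure. Midnight can reach at most 50.0%, and it passes dusk's figure with a capture above 61.1%. Its partner is there from the start, so the reckoning takes midnight above that capture and calls midnight higher.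

The forecast also says midnight, with dusk at 26% and midnight at 35%, a midnight capture of 70.0%: “Midnight has partner present in full while intermediate is highest.”

The flasks give 27.3% for dusk and 45.1% for midnight, so midnight finishes higher, with captures of 34.1% and 90.3%.

    partner + intermediate → target (k = 3.70 /M/min)
    2 intermediate → homo product (k = 3.10 /M/min)
    substrate → intermediate (k = 0.0200 /min)
    crystals ⇌ target, rate k4*(cs4 - [target]) while solid is left; crystals form when [target] > cs4 (solubility = 0.220 mM, k = 0.600 /min)

In dusk, the half-life of substrate, 0.58 h, is ten times shorter than the feed of 6.0 h, and at the end of the feed homo product holds 72.7% against 26.8% in target. In midnight, at 0.578 h, intermediate goes to target at 0.86 of its rate to homo product. With 34 mM of substrate on midnight's partner, midnight's capture gives 26.6%. That neighbour flask gives 28.6%, with 2.8% of its partner left.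

(The numbers in the tables were generated by integration with constants of no real substance, noise included.)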